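**Plan**
1. Retrosynthesis: the six phenols are masked as benzyl ethers and the 3-OH as a benzoate. Ring C is then cut at C4a–C4 and at C2–C3 in one operation (formal [4+2], oxa-Povarov) into an O-aryl oxocarbenium ion (ring A–O1–C2–ring B) and the (E)-enol benzoate of ring D (C3=C4).
2. Enabling feature: C2 carries both O1 and the para-oxygenated ring B, so it is an ionisable acetal-level carbon. C4 is benzylic to ring D, whose 2- and 4-oxygens stabilise a cation there. C4a of ring A is para to the 7-oxygen and ortho to O1, hence nucleophilic.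
3. Forward, ring D half: 2-methoxyresorcinol is benzylated and formylated, the aldehyde is turned into an (E)-alkenylboron compound and then into the (E)-enol benzoate.
4. Forward, ring A/B half: 3,4-bis(benzyloxy)benzaldehyde and two molecules of 3-(benzyloxy)phenol give a symmetric diaryl acetal. The halves are joined and ring C is closed in step 7; debenzoylation and hydrogenolysis finish.
5. Stereochemistry: C2, C3 and C4 all arise in step 7. The absolute sense comes from the chiral counter-anion of a Brønsted acid; 2,3-trans and 3,4-trans come from the E-alkene and an all-equatorial ring closure.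

Key step: step 7

Assumption: the sense of induction of the chiral acid in step 7 cannot be predicted reliably; the route is written for the catalyst enantiomer that gives the (2R,3S) adduct, both enantiomers being accessible.

**Step 1**
Reactants: 1 2-methoxybenzene-1,3-diol
Product: 2 1,3-bis(benzyloxy)-2-methoxybenzene
Conditions: BnBr, K2CO3, DMF, 60 °C
Reagents that add atoms: benzyl bromide BrCc1ccccc1
Why: Williamson ether synthesis, in which both phenoxides are alkylated by the benzylic bromide in SN2 fashion; no stereocentre is formed.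

**Step 2**
Reactants: 2 1,3-bis(benzyloxy)-2-methoxybenzene
Product: 4 2,4-bis(benzyloxy)-3-methoxybenzaldehyde, via iminium salt 3 (not isolated)
Conditions: POCl3, DMF, 0 → 70 °C; then ice-water
Reagents that add atoms: N,N-dimethylformamide CN(C)C=O; water O
Why: Vilsmeier–Haack formylation, in which the chloroiminium ion attacks the position ortho to one benzyloxy group and para to the other (the two such positions are equivalent by symmetry), and water hydrolyses iminium salt 3 to the aldehyde.

**Step 3**
Reactants: 4 2,4-bis(benzyloxy)-3-methoxybenzaldehyde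
Product: 5 (E)-2-{2-[2,4-bis(benzyloxy)-3-methoxyphenyl]ethenyl}-4,4,5,5-tetramethyl-1,3,2-dioxaborolane
Conditions: CH2(Bpin)2, LiTMP, THF, 0 °C; then 4, −78 °C → rt
Reagents that add atoms: bis(4,4,5,5-tetramethyl-1,3,2-dioxaborolan-2-yl)methane CC1(C)OB(CB2OC(C)(C)C(C)(C)O2)OC1(C)C
Why: Boron-Wittig olefination, in which lithiated bis(pinacolboryl)methane adds to the aldehyde and syn-elimination of the borate should leave the aryl group and the remaining boryl group trans.

**Step 4**
Reactants: 5 (E)-alkenyl pinacol boronate
Product: 6 potassium (E)-{2-[2,4-bis(benzyloxy)-3-methoxyphenyl]ethenyl}trifluoroborate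
Conditions: KHF2, MeOH/H2O, rt
Reagents that add atoms: potassium hydrogen difluoride F.[F-].[K+]
Why: Standard conversion of a pinacol boronate into the bench-stable trifluoroborate salt with retention of alkene geometry, giving the boron partner best precedented for the next step.

**Step 5**
Reactants: 6 potassium (E)-alkenyltrifluoroborate
Product: 7 (E)-2-[2,4-bis(benzyloxy)-3-methoxyphenyl]ethenyl benzoate
Conditions: PhCO2H, CuBr (10 mol%), DMAP (20 mol%), 4 Å MS, O2 (1 atm), MeCN/CH2Cl2, 40 °C
Reagents that add atoms: benzoic acid OC(=O)c1ccccc1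
Why: Chan–Lam-type oxidative C–O coupling of an alkenyltrifluoroborate with a carboxylic acid, which should proceed with retention of the E geometry and puts C3 at its final oxidation level.

**Step 6**
Reactants: 8 3,4-bis(benzyloxy)benzaldehyde; 9 3-(benzyloxy)phenol (2.2 equiv)
Product: 11 1,2-bis(benzyloxy)-4-{bis[3-(benzyloxy)phenoxy]methyl}benzene, via benzal chloride 10 (not isolated)
Conditions: SOCl2, DMF (cat.), CH2Cl2, 0 °C → rt; evaporation; then 9, NaH, THF/DMF, 0 °C → rt
Reagents that add atoms: none
Why: Deoxydichlorination of the aldehyde followed by double substitution of the geminal dichloride by the phenoxide oxygen, the classical route to diaryl acetals; the acetal carbon is not stereogenic because both aryloxy groups are the same.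

**Step 7**
Reactants: 11 diaryl acetal (1.3 equiv); 7 (E)-enol benzoate
Product: 14 (2R,3S,4S)-7-(benzyloxy)-2-[3,4-bis(benzyloxy)phenyl]-4-[2,4-bis(benzyloxy)-3-methoxyphenyl]-3,4-dihydro-2H-chromen-3-yl benzoate, via aryl oxocarbenium ion 12 (not isolated), via benzylic cation 13 (not isolated)
Conditions: IDPi chiral Brønsted acid (5 mol%, the enantiomer that delivers the (2R,3S) adduct; imidodiphosphorimidate from two 3,3'-diaryl-BINOL units, N-triflyl), CH2Cl2, −60 °C, slow addition of 7
Reagents that add atoms: none
Why: Proposed new method: the chiral acid protonates an aryloxy oxygen of symmetric acetal 11 (either ionisation gives the same ion) and releases 3-(benzyloxy)phenol, leaving O-aryl oxocarbenium ion 12 as a contact ion pair with the chiral anion; C3 of enol benzoate 7 attacks C2 of 12 to give benzylic cation 13, which is trapped at C4 by C4a of ring A, and loss of the C4a proton returns the acid. The closest known reaction type is the SnCl4-promoted oxa-Povarov reaction (a stepwise Prins/Friedel–Crafts formal [4+2] of O-aryl oxocarbenium ions with styrenes and 1-propenylarenes), and the asymmetric element is borrowed from chiral Brønsted acid catalysed Povarov reactions and from IDPi-catalysed additions to oxocarbenium ion pairs; new are the chiral-anion control of the oxa variant and the enol ester as two-carbon partner. Ring C is the only ring closed, by 6-endo attack of the C4a=C8a π bond of ring A on the C4 cation (intramolecular Friedel–Crafts alkylation), the 2-oxadiene C4a=C8a–O1=C2 and the alkene C3=C4 supplying the six atoms. C2 and C3 are set together in the first C–C bond formation, the chiral anion choosing the face of the E-configured ion 12 and the E geometry of 7 in an endo approach (ring D under ring A) placing H2 and H3 trans; C4 is set in the ring closure under substrate control, ring D going equatorial and trans to the 3-benzoyloxy group, which may also bridge the cation as a dioxolanylium ion and enforce trans opening. The step needs regioselectivity in the alkene (C3 and not C4 bonds to C2), secured by the 2- and 4-benzyloxy groups of ring D, which stabilise the C4 cation far better than the benzoyloxy group would stabilise a C3 cation; regioselectivity in ring A, secured by the 7-benzyloxy group para to C4a and by crowding at the carbon between the two oxygens; and all-trans diastereoselectivity, secured by the E-alkene and the equatorial preference of the three substituents.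

**Step 8**
Reactants: 14 chroman-3-yl benzoate
Product: 15 (2R,3S,4S)-7-(benzyloxy)-2-[3,4-bis(benzyloxy)phenyl]-4-[2,4-bis(benzyloxy)-3-methoxyphenyl]-3,4-dihydro-2H-chromen-3-ol
Conditions: K2CO3, MeOH/THF, rt
Reagents that add atoms: none
Why: Base-catalysed transesterification (methanolysis) of the secondary benzoate; the benzyl ethers survive and, with no free phenol present, none of the three stereocentres can epimerise.

**Step 9**
Reactants: 15 pentabenzyl chroman-3-ol
Product: 16 (2R,3S,4R)-2-(3,4-dihydroxyphenyl)-4-(2,4-dihydroxy-3-methoxyphenyl)-3,4-dihydro-2H-chromene-3,7-diol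
Conditions: H2 (1 atm), Pd(OH)2/C, THF/MeOH, rt; filtration under argon
Reagents that add atoms: none
Why: Hydrogenolysis of the five aryl benzyl ethers under neutral conditions, the standard unmasking of benzylated flavan-3-ols, which should leave the C2–O1 bond, the C4–aryl bond, the methyl ether and all stereocentres untouched.

**Compound list**
1 | 2-methoxybenzene-1,3-diol (2-methoxyresorcinol) | COc1c(O)cccc1O | starting material
2 | 1,3-bis(benzyloxy)-2-methoxybenzene | COc1c(OCc2ccccc2)cccc1OCc1ccccc1 | intermediate
3 | N-[2,4-bis(benzyloxy)-3-methoxybenzylidene]-N-methylmethanaminium dichlorophosphate (iminium salt) | COc1c(OCc2ccccc2)ccc(C=[N+](C)C)c1OCc1ccccc1.[O-]P(=O)(Cl)Cl | intermediate (not isolated)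
4 | 2,4-bis(benzyloxy)-3-methoxybenzaldehyde | COc1c(OCc2ccccc2)ccc(C=O)c1OCc1ccccc1 | intermediate
5 | (E)-2-{2-[2,4-bis(benzyloxy)-3-methoxyphenyl]ethenyl}-4,4,5,5-tetramethyl-1,3,2-dioxaborolane | COc1c(OCc2ccccc2)ccc(/C=C/B2OC(C)(C)C(C)(C)O2)c1OCc1ccccc1 | intermediate
6 | potassium (E)-{2-[2,4-bis(benzyloxy)-3-methoxyphenyl]ethenyl}trifluoroborate | COc1c(OCc2ccccc2)ccc(/C=C/[B-](F)(F)F)c1OCc1ccccc1.[K+] | intermediate
7 | (E)-2-[2,4-bis(benzyloxy)-3-methoxyphenyl]ethenyl benzoate | COc1c(OCc2ccccc2)ccc(/C=C/OC(=O)c2ccccc2)c1OCc1ccccc1 | intermediate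
8 | 3,4-bis(benzyloxy)benzaldehyde | O=Cc1ccc(OCc2ccccc2)c(OCc2ccccc2)c1 | starting material
9 | 3-(benzyloxy)phenol | Oc1cccc(OCc2ccccc2)c1 | starting material
10 | 1,2-bis(benzyloxy)-4-(dichloromethyl)benzene (benzal chloride) | ClC(Cl)c1ccc(OCc2ccccc2)c(OCc2ccccc2)c1 | intermediate (not isolated)
11 | 1,2-bis(benzyloxy)-4-{bis[3-(benzyloxy)phenoxy]methyl}benzene (symmetric diaryl acetal) | C(Oc1cccc(OCc2ccccc2)c1)(Oc1cccc(OCc2ccccc2)c1)c1ccc(OCc2ccccc2)c(OCc2ccccc2)c1 | intermediate
12 | [3-(benzyloxy)phenyl][3,4-bis(benzyloxy)benzylidene]oxonium (O-aryl oxocarbenium ion, paired with the catalyst anion) | c1ccc(COc2cccc([O+]=Cc3ccc(OCc4ccccc4)c(OCc4ccccc4)c3)c2)cc1 | intermediate (not isolated)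
13 | open-chain benzylic cation after C2–C3 bond formation (flavan numbering: 2R,3S; cation at C4 on ring D) | c1ccc(COc2cccc(O[C@H](c3ccc(OCc4ccccc4)c(OCc4ccccc4)c3)[C@H]([CH+]c3ccc(OCc4ccccc4)c(OC)c3OCc3ccccc3)OC(=O)c3ccccc3)c2)cc1 | intermediate (not isolated)
14 | (2R,3S,4S)-7-(benzyloxy)-2-[3,4-bis(benzyloxy)phenyl]-4-[2,4-bis(benzyloxy)-3-methoxyphenyl]-3,4-dihydro-2H-chromen-3-yl benzoate (2,3-trans, 3,4-trans) | COc1c(OCc4ccccc4)ccc([C@@H]2c3ccc(OCc4ccccc4)cc3O[C@H](c3ccc(OCc4ccccc4)c(OCc4ccccc4)c3)[C@H]2OC(=O)c2ccccc2)c1OCc1ccccc1 | intermediate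
15 | (2R,3S,4S)-7-(benzyloxy)-2-[3,4-bis(benzyloxy)phenyl]-4-[2,4-bis(benzyloxy)-3-methoxyphenyl]-3,4-dihydro-2H-chromen-3-ol (2,3-trans, 3,4-trans) | COc1c(OCc4ccccc4)ccc([C@@H]2c3ccc(OCc4ccccc4)cc3O[C@H](c3ccc(OCc4ccccc4)c(OCc4ccccc4)c3)[C@H]2O)c1OCc1ccccc1 | intermediate
16 | (2R,3S,4R)-2-(3,4-dihydroxyphenyl)-4-(2,4-dihydroxy-3-methoxyphenyl)-3,4-dihydro-2H-chromene-3,7-diol (same geometry as 15; the C4 descriptor changes only because the free phenols alter the CIP priorities) | COc1c(O)ccc([C@@H]2c3ccc(O)cc3O[C@H](c3ccc(O)c(O)c3)[C@H]2O)c1O | target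

**Step count and risks**
Total steps: 9. Longest linear sequence: 8 steps (steps 1, 2, 3, 4, 5, 7, 8, 9); step 6 is the second branch.

Steps most likely to fail:

1. Step 7 (proposed new method). The chiral ion pair may give poor facial selectivity, or the strong acid may consume the electron-rich alkene by cationic oligomerisation before the acetal ionises. The fallback runs the cyclisation in its known achiral Lewis-acid form and secures the absolute configuration with an auxiliary on the C3 oxygen. Trifluoroborate 6 is coupled under the conditions of step 5 with (1S)-camphanic acid to give the (E)-enol camphanate F1. F1 and acetal 11 with SnCl4 in CH2Cl2 at −78 °C should give the two all-trans adducts, the (2R,3S,4S)-chromanyl camphanate F2 and the (2S,3R,4R)-chromanyl camphanate F3. These are diastereomers and are separated by crystallisation or chromatography. Methanolysis of F2 under the conditions of step 8 gives 15, where the route is rejoined.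

2. Step 6. The electron-rich benzal chloride may hydrolyse, stop at monosubstitution, or alkylate the ambident phenoxide at carbon. The fallback changes the oxocarbenium precursor to an α-acetoxy ether made without a cationic benzylic chloride. Aldehyde 8 with CHCl3 and DBU gives the trichloromethyl carbinol F4. Jocic–Reeve reaction of F4 with phenol 9 and NaOH in DME/H2O, in which the gem-dichloroepoxide is opened by the phenoxide oxygen in an SN2 step, gives the α-aryloxy acid F5. Oxidative decarboxylation of F5 with Pb(OAc)4 and pyridine in THF gives the α-acetoxy ether F6. F6 is used in step 7 in place of 11 (loss of acetic acid gives the same ion 12), and the route is rejoined at 14.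

3. Step 5. The electron-rich styrenyl boron reagent may suffer protodeboronation or oxidative homocoupling, the alkene geometry may erode, or DMAP may strip the acyl group from the product. The fallback builds the enol ester from the homologous aldehyde and bypasses steps 3 to 5. Wittig reaction of 4 with Ph3P=CHOMe (from the phosphonium chloride and KOtBu, THF) gives the methyl enol ether F7. Hydrolysis with aqueous HCO2H gives the arylacetaldehyde F8. O-Benzoylation of its enol (BzCl, Et3N, DMAP, CH2Cl2) should give 7 together with the (Z)-enol benzoate F9. The isomers are separated by chromatography and F9 is re-equilibrated with catalytic iodine, rejoining the route at 7.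

**Further compounds**
F1 | step 7 | (E)-2-[2,4-bis(benzyloxy)-3-methoxyphenyl]ethenyl (1S,4R)-4,7,7-trimethyl-3-oxo-2-oxabicyclo[2.2.1]heptane-1-carboxylate | CC1(C)[C@@]2(C)CC[C@@]1(OC2=O)C(=O)O/C=C/c1ccc(OCc2ccccc2)c(OC)c1OCc1ccccc1
F2 | step 7 | (2R,3S,4S)-7-(benzyloxy)-2-[3,4-bis(benzyloxy)phenyl]-4-[2,4-bis(benzyloxy)-3-methoxyphenyl]-3,4-dihydro-2H-chromen-3-yl (1S,4R)-camphanate | COc1c(OCc4ccccc4)ccc([C@@H]2c3ccc(OCc4ccccc4)cc3O[C@H](c3ccc(OCc4ccccc4)c(OCc4ccccc4)c3)[C@H]2OC(=O)[C@@]23CC[C@@](C)(C(=O)O2)C3(C)C)c1OCc1ccccc1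
F3 | step 7 | (2S,3R,4R)-7-(benzyloxy)-2-[3,4-bis(benzyloxy)phenyl]-4-[2,4-bis(benzyloxy)-3-methoxyphenyl]-3,4-dihydro-2H-chromen-3-yl (1S,4R)-camphanate | COc1c(OCc4ccccc4)ccc([C@H]2c3ccc(OCc4ccccc4)cc3O[C@@H](c3ccc(OCc4ccccc4)c(OCc4ccccc4)c3)[C@@H]2OC(=O)[C@@]23CC[C@@](C)(C(=O)O2)C3(C)C)c1OCc1ccccc1
F4 | step 6 | 1-[3,4-bis(benzyloxy)phenyl]-2,2,2-trichloroethanol (racemic) | OC(c1ccc(OCc2ccccc2)c(OCc2ccccc2)c1)C(Cl)(Cl)Cl
F5 | step 6 | 2-[3-(benzyloxy)phenoxy]-2-[3,4-bis(benzyloxy)phenyl]acetic acid (racemic) | OC(=O)C(Oc1cccc(OCc2ccccc2)c1)c1ccc(OCc2ccccc2)c(OCc2ccccc2)c1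
F6 | step 6 | [3-(benzyloxy)phenoxy][3,4-bis(benzyloxy)phenyl]methyl acetate (racemic) | CC(=O)OC(Oc1cccc(OCc2ccccc2)c1)c1ccc(OCc2ccccc2)c(OCc2ccccc2)c1
F7 | step 5 | 1,3-bis(benzyloxy)-2-methoxy-4-(2-methoxyethenyl)benzene (E/Z mixture) | COC=Cc1ccc(OCc2ccccc2)c(OC)c1OCc1ccccc1
F8 | step 5 | [2,4-bis(benzyloxy)-3-methoxyphenyl]acetaldehyde | O=CCc1ccc(OCc2ccccc2)c(OC)c1OCc1ccccc1
F9 | step 5 | (Z)-2-[2,4-bis(benzyloxy)-3-methoxyphenyl]ethenyl benzoate | COc1c(OCc2ccccc2)ccc(/C=C\OC(=O)c2ccccc2)c1OCc1ccccc1
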